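**Retrosynthetic overview**

1. Target 16 ⇐ 9‑O‑methyl ether 15 (thiolate demethylation) ⇐ 8‑hydroxypterocarpan 13, by annulating the D‑ring 2,2‑dimethylpyran onto 8‑OH/C7 (formed last).
2. 13 ⇐ benzodipyran 8 + quinone 12 by a chiral‑Ti formal [3+2] with the 2H‑chromene C=C. This forms C6a–C6b and C11a–O11 (the dihydrofuran ring), sets both stereocentres, and rearomatizes the D ring with only 8‑OH free.
3. 12 ⇐ arene 11 by oxidative dearomatization; 11 ⇐ 1,2,4‑trimethoxybenzene + prenyl bromide (lithiation between the two methoxy groups).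
4. 8 ⇐ salicylaldehyde 6 + vinylphosphonium salt (O5 pyran ring) ⇐ resorcinol (A ring, linear dimethylpyran built first).
5. Ring order: A → A‑ring dimethylpyran → O5 pyran → dihydrofuran (D ring arrives preformed) → D‑ring dimethylpyran.

Assumption: the target is (6aR,11aR), as read from the SMILES. The enantiomer of the TADDOL–Ti complex that gives this configuration is used; the facial sense is checked in the first run.

**Route**

Step 1
Reactants: 1 resorcinol; 2 3‑methylbut‑2‑enoic acid
Product: 3 7‑hydroxy‑2,2‑dimethylchroman‑4‑one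
Conditions: MeSO3H/P2O5 (Eaton's reagent), 70 °C
Reagents that add atoms: 3‑methylbut‑2‑enoic acid, CC(C)=CC(=O)O
Why: Friedel–Crafts acylation at C4 of resorcinol followed by intramolecular oxa‑Michael closure gives the 7‑hydroxychromanone.

Step 2
Reactants: 3
Product: 4 2,2‑dimethyl‑2H‑chromen‑7‑ol
Conditions: LiAlH4, THF, 0 °C → reflux; then 2 M HCl work‑up, rt (one pot)
Reagents that add atoms: none
Why: Ketone reduction gives a benzylic carbinol para to the 7‑oxygen, which dehydrates readily under acid (E1) to the chromene.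

Step 3
Reactants: 4; 5 paraformaldehyde
Product: 6 7‑hydroxy‑2,2‑dimethyl‑2H‑chromene‑6‑carbaldehyde
Conditions: MgCl2, Et3N, (CH2O)n, MeCN, reflux
Reagents that add atoms: paraformaldehyde, C=O
Why: Mg‑phenoxide‑directed ortho‑formylation (Casnati–Skattebøl) goes to the less hindered ortho carbon C6 rather than C8 (flanked by two oxygens), fixing the linear pattern.

Step 4
Reactants: 6; 7 vinyltriphenylphosphonium bromide
Product: 8 2,2‑dimethyl‑2H,8H‑pyrano[3,2‑g]chromene (linear benzodipyran, one unsubstituted 2H‑chromene ring)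
Conditions: NaH, THF, 0 °C; then 7, reflux
Reagents that add atoms: vinyltriphenylphosphonium bromide, C=C[P+](c1ccccc1)(c1ccccc1)c1ccccc1.[Br-] (supplies CH2–CH=)
Why: Schweizer chromene synthesis: the phenoxide adds to the vinylphosphonium salt and the resulting ylide closes by intramolecular Wittig reaction on the ortho aldehyde.

Step 5
Reactants: 9 1,2,4‑trimethoxybenzene; 10 prenyl bromide
Product: 11 1,2,4‑trimethoxy‑3‑(3‑methylbut‑2‑en‑1‑yl)benzene
Conditions: n‑BuLi, THF, 0 °C → rt; CuI (10 mol %), then 10, −78 °C → rt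
Reagents that add atoms: prenyl bromide, CC(C)=CCBr
Why: Directed ortho‑metalation occurs at C3 between the 2‑ and 4‑methoxy groups, and Cu‑mediated SN2 allylation delivers the linear prenyl group.

Step 6
Reactants: 11
Product: 12 2‑methoxy‑3‑(3‑methylbut‑2‑en‑1‑yl)‑1,4‑benzoquinone
Conditions: CAN (2.5 equiv), MeCN–H2O, 0 °C, 15 min; extract into CH2Cl2, short silica plug, dry over 4 Å MS; used at once
Reagents that add atoms: water, O (supplies both quinone oxygens; the two para methoxy groups leave as MeOH)
Why: CAN oxidative demethylation of the para‑dimethoxy pair (C1/C4) dearomatizes the arene to the 2‑methoxy‑p‑quinone, and the short, cold reaction leaves the prenyl alkene untouched.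

Step 7 (key step)
Reactants: 12 (1.3 equiv); 8
Product: 13 (6aR,11aR)‑cis‑pterocarpan with the linear 2,2‑dimethylpyran on the A ring (C2–C/C3–O), 8‑OH, 9‑OMe, 10‑prenyl, 7‑H
Conditions: TADDOL/TiCl4/Ti(OiPr)4 (TADDOLate‑TiCl2, 2.5 equiv) of the handedness that delivers (6aR,11aR)‑13, CH2Cl2, −78 °C; add 12, then 8, −78 → −40 °C; NaHCO3 quench
Reagents that add atoms: none
Why: Ti(IV)–TADDOLate‑promoted 2‑alkoxyquinone/2H‑chromene formal [3+2] cycloaddition: Ti chelates C1=O and the OMe of 12, so chromene C3 attacks quinone C5 and the C4 carbonyl oxygen traps the benzylic cation at chromene C4; the chiral Ti complex selects the alkene face (sets C6a), the 6/5 closure can only be cis (sets C11a), and tautomerization rearomatizes the D ring with only 8‑OH free.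
- Chemoselectivity: the 2,2‑dimethylchromene C=C is shielded by its gem‑dimethyl group, and the prenyl alkene is less nucleophilic than the p‑alkoxystyrene.
- Any [2+2] adduct is converted to 13 on warming or with a trace of acid; the ee is upgraded by recrystallization of 13 if needed.

Step 8
Reactants: 13; 14 1,1‑diethoxy‑3‑methylbut‑2‑ene (prenal diethyl acetal)
Product: 15 9‑O‑methyl‑lespecyrtin E4 (13 with a 2,2‑dimethyl‑2H‑pyran fused at C7–C/C8–O)
Conditions: 14 (2 equiv), 3‑picoline, p‑xylene, 140 °C (−EtOH), N2
Reagents that add atoms: 1,1‑diethoxy‑3‑methylbut‑2‑ene, CCOC(OCC)C=C(C)C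
Why: Base‑mediated phenol/enal‑acetal chromenylation (aryl mixed acetal → ortho C–C bond → o‑quinone methide → oxa‑6π electrocyclization); C7 is the only free position ortho to 8‑OH, and the non‑acidic medium leaves the benzylic C11a–O bond and both stereocentres untouched.

Step 9
Reactants: 15
Product: 16 lespecyrtin E4
Conditions: EtSNa (5 equiv), DMF, 110 °C; aq. NH4Cl
Reagents that add atoms: none
Why: SN2 demethylation by thiolate at the only methyl ether, which is di‑ortho‑substituted and therefore activated; the ring ethers are far slower, and the alkenes and stereocentres are inert to nucleophilic, non‑acidic conditions.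

**Compound list**

1 | resorcinol | Oc1cccc(O)c1 | starting material
2 | 3‑methylbut‑2‑enoic acid | CC(C)=CC(=O)O | starting material
3 | 7‑hydroxy‑2,2‑dimethylchroman‑4‑one | CC1(C)CC(=O)c2ccc(O)cc2O1 | intermediate
4 | 2,2‑dimethyl‑2H‑chromen‑7‑ol | CC1(C)C=Cc2ccc(O)cc2O1 | intermediate
5 | paraformaldehyde | C=O | starting material
6 | 7‑hydroxy‑2,2‑dimethyl‑2H‑chromene‑6‑carbaldehyde | CC1(C)C=Cc2cc(C=O)c(O)cc2O1 | intermediate
7 | vinyltriphenylphosphonium bromide | C=C[P+](c1ccccc1)(c1ccccc1)c1ccccc1.[Br-] | starting material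
8 | 2,2‑dimethyl‑2H,8H‑pyrano[3,2‑g]chromene | CC1(C)C=Cc2cc3C=CCOc3cc2O1 | intermediate
9 | 1,2,4‑trimethoxybenzene | COc1ccc(OC)c(OC)c1 | starting material
10 | prenyl bromide | CC(C)=CCBr | starting material
11 | 1,2,4‑trimethoxy‑3‑prenylbenzene | COc1ccc(OC)c(CC=C(C)C)c1OC | intermediate
12 | 2‑methoxy‑3‑prenyl‑1,4‑benzoquinone | COC1=C(CC=C(C)C)C(=O)C=CC1=O | intermediate
13 | (6aR,11aR)‑8‑hydroxy‑9‑methoxy‑10‑prenylpterocarpan with a 2,2‑dimethylpyran fused at C2–C/C3–O of the A ring | CC(C)=CCc1c(OC)c(O)cc2c1O[C@H]1c3cc4c(cc3OC[C@@H]21)OC(C)(C)C=C4 | intermediate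
14 | 1,1‑diethoxy‑3‑methylbut‑2‑ene | CCOC(OCC)C=C(C)C | starting material
15 | 9‑O‑methyl‑lespecyrtin E4 | CC(C)=CCc1c(OC)c2c(c3c1O[C@H]1c4cc5c(cc4OC[C@@H]31)OC(C)(C)C=C5)C=CC(C)(C)O2 | intermediate
16 | lespecyrtin E4 | CC(C)=CCc1c(O)c2c(c3c1O[C@H]1c4cc5c(cc4OC[C@@H]31)OC(C)(C)C=C5)C=CC(C)(C)O2 | target

**Totals**

Total steps: 9. Longest linear sequence: 7 (steps 1–4, 7, 8, 9); the D‑ring branch (steps 5–6) joins at step 7.

**Steps most likely to fail**

1. Step 7. Risks: the level of facial selectivity, competing [2+2]/[5+2] adducts, and attack by the other alkenes. Fallback: drop the cycloaddition and set C6a by Ru–TsDPEN asymmetric transfer hydrogenation with dynamic kinetic resolution of the corresponding 2′‑oxygenated isoflavanone, then close the dihydrofuran under acid to the cis‑pterocarpan.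
2. Step 9. Risk: hot thiolate may open the benzylic C11a–O bond or give incomplete demethylation. Fallback: change the protecting group and the order of events. Hydrolyse 12 to the 2‑hydroxyquinone and O‑allylate it (allyl bromide, Ag2O), run the cycloaddition on the allyloxyquinone, remove the allyl group with Pd(PPh3)4/morpholine at rt, and chromenylate the resulting 8,9‑catechol last (C7 is its only open ortho position).
3. Step 8. Risk: C7 is activated by only one oxygen and lies next to the ring fusion, so chromenylation may be slow. Fallback: form the O–C bond first by alkylating 8‑OH with 3‑chloro‑3‑methylbut‑1‑yne (CuCl2 cat., DBU), then build the C7–C bond by thermal propargyl Claisen rearrangement/6π closure in xylene.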